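Each product made costs one substrate and one reagent, so in the east run the substrate left, bound forms counted, stays ahead of the reagent left by 120 mM however the flask runs. Reagent is therefore the limiting reagent there, and I count everything in y, the fraction of the reagent charge turned into product.

| setting | west | south | north-east | south-west | east |
|---|---|---|---|---|---|
| substrate | 120 mM | 48.0 mM | 120 mM | 120 mM | 240 mM |
| reagent | 240 mM | 168 mM | 240 mM | 480 mM | 120 mM |
| free catalyst | 0.240 mM | 0.240 mM | 0.360 mM | 0.240 mM | 0.240 mM |
| time |  |  |  |  | 36 min |

| run | time / min | [product] / mM |
|---|---|---|
| west run | 4.5 | 12.1 |
| west run | 9.0 | 22.9 |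
| west run | 14 | 33.2 |
| west run | 18 | 40.6 |
| west run | 22 | 48.0 |
| west run | 27 | 54.3 |
| west run | 32 | 63.5 |
| west run | 36 | 68.5 |
| south run | 4.5 | 7.1 |
| south run | 9.0 | 9.8 |
| south run | 14 | 16.4 |
| south run | 18 | 21.0 |
| south run | 22 | 21.2 |
| south run | 27 | 24.5 |
| south run | 32 | 26.3 |
| south run | 36 | 27.3 |
| north-east run | 4.5 | 18.0 |
| north-east run | 9.0 | 34.5 |
| north-east run | 14 | 45.4 |
| north-east run | 18 | 56.8 |
| north-east run | 22 | 63.9 |
| north-east run | 27 | 72.1 |
| north-east run | 32 | 78.2 |
| north-east run | 36 | 83.1 |
| south-west run | 4.5 | 18.9 |
| south-west run | 9.0 | 36.4 |
| south-west run | 14 | 48.3 |
| south-west run | 18 | 58.6 |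
| south-west run | 22 | 64.5 |
| south-west run | 27 | 74.2 |
| south-west run | 32 | 79.4 |
| south-west run | 36 | 81.7 |

(scatter of a reading: 1 mM)

- Overall: substrate + reagent -> product, with free catalyst as catalyst.
- Constant volume, constant temperature.
- A reading of a species includes what of it is bound.
- "The second partner" is reagent.
- An order is taken over about fifteen percent of the charge, up and down.

1. the power of [reagent] that the first rate follows, about the charge of the west run; measure it at two percent of substrate made into product
2. the power of [substrate] that the first rate follows, about the charge of the west run; measure it at two percent of substrate made into product (one fixed amount of product, the same in the runs compared)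
3. the south run starts with 72.0 mM less of substrate and of reagent than the west run, and with no product. Compared where both hold the same amount of substrate, once fifteen percent of what the south run was charged with has turned into product, is the south run faster, slower or alike (within a tenth)?
4. product in the east run at 36 min, as a share of the substrate charged

A fraction y of the reagent is y times 0.500 of the substrate, so the first ceiling on the east share, at y equal to 1, is 50.0%. To tighten it I treat the east run as pseudo-first-order in reagent, an approximation of mine, its substrate being in excess. The rate of turning y is then c(1 − y), which integrates to

y = 1 − exp(−c·t), or c = −ln(1 − y)/t.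

I call c the reagent clock of a run up to time t. The west run's first reading gives a clock of 0.0115 min⁻¹, a reading good to about 8.26%. It is faster than the first-reading clocks of the south run, 0.00960 min⁻¹, and the south-west run, 0.00893 min⁻¹. The west clock also slows to 0.00933 min⁻¹ over the whole west run. Held for 36 min, the fast clock gives the upper end of my bracket, a hand estimate and no proof:

share = 16.9%.

For the lower end, again an estimate, I take the slower whole-run clock of the two runs charged with 120 mM substrate at this catalyst, the south-west run's 0.00518 min⁻¹. I go no tighter by hand, since the east charge has a lower ratio of reagent to substrate than any run so far. That gives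

share = 8.51%.

The forecast says 20.5%, within 17.5% to 24%, from a millimolar product of “about 49 at 36 min, or roughly 20%”. It also gives 0.65 for the reagent order, 0.4 for the substrate order, and the south run faster. Even its low end stands above the upper end of my bracket.

The east run gives 13.7%, inside my bracket and below the forecast's low end, with orders of 0.86 in reagent and 0.22 in substrate, and the south run faster. The turning of free catalyst into spent catalyst makes no difference to that east share.

    free catalyst + substrate ⇌ catalyst-substrate complex, settled at all times (28.30 M⁻¹)
    catalyst-substrate complex + reagent → product + free catalyst (154.2 M⁻¹ min⁻¹)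
    2 free catalyst → 2 spent catalyst (84.00 M⁻¹ min⁻¹)
    substrate + reagent ⇌ idle substrate-reagent adduct, settled at all times (15.20 M⁻¹)

The east clock over the whole run comes to 0.00888 min⁻¹, which is 0.772 of the west first-reading clock. Scaled by the catalyst charge, that west clock becomes 0.0172 min⁻¹ for the north-east run, and it puts product at a quarter of the substrate charge there at 7.74 min, and the north-east run reached that quarter at 8.04 min.

(All runs come from a simulation for an exercise.)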